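**Retrosynthetic overview**
1. Target ⇐ its bis-pivalate ⇐ β-(α-hydroxybenzyl)-γ-butyrolactone + 4-(bromomethyl)-2-methoxyphenyl pivalate: the C8'–C7' bond is made by enolate alkylation anti to the C8 substituent, which sets C8'.
2. The lactone, the only ring that is built, ⇐ an open seco-type triol: the unhindered C9' carbinol is dehydrogenated, O9 closes to the lactol, and a second dehydrogenation gives the lactone, the order presumed for the plant dehydrogenase.
3. Triol ⇐ vanillin pivalate + 4-hydroxybutanal (as its lactol, from 2,3-dihydrofuran): the C7–C8 bond and both stereocentres come from an L-proline anti-aldol, followed by reduction.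
4. Ring order: both arenes are bought as vanillin; the butyrolactone is formed in step 3, before the second aryl unit is attached.

Assumption: lignan numbering is used (C7–C8–C9 = hydroxybenzyl arm and lactone CH2O; C7'–C8'–C9' = benzyl arm and lactone C=O); the target is the (7R,8R,8'R) isomer with a trans-disubstituted lactone.

**Step 1**
Reactants: 1 vanillin
Product: 2 4-formyl-2-methoxyphenyl pivalate
Conditions: PivCl, Et3N, DMAP (5 mol %), CH2Cl2, 0 °C → rt
Reagents that add atoms: pivaloyl chloride, CC(C)(C)C(Cl)=O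
Why: DMAP-catalysed O-acylation of the phenol; the ester removes the donor character of the phenol so that the aldehyde is a competent aldol acceptor, and it withstands borohydride, aerobic oxidation and amide base at −78 °C; no stereocentre is involved.

**Step 2**
Reactants: 2 4-formyl-2-methoxyphenyl pivalate; 3 2,3-dihydrofuran
Product: 6 triol 4-[(1R,2R)-1,4-dihydroxy-2-(hydroxymethyl)butyl]-2-methoxyphenyl pivalate, via tetrahydrofuran-2-ol 4 (not isolated), via anti-aldol hemiacetal 5 (not isolated)
Conditions: 3, H2O (1.2 equiv), Amberlyst-15 (cat.), DMF, 0 °C → rt, filtered; added over 24 h to 2 (2 equiv), L-proline (20 mol %), DMF, 4 °C; then MeOH, NaBH4, 0 °C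
Reagents that add atoms: water, O
Why: Acid-catalysed hydration of the enol ether gives lactol 4, whose open form (4-hydroxybutanal) enters a proline-catalysed direct cross-aldol (enamine catalysis, Houk–List transition state) in which the (E)-enamine of L-proline attacks the Re face of the non-enolisable aldehyde 2, setting C7 (R) and C8 together as the anti adduct (about 4:1 anti:syn and ≥95% ee expected; the adduct is shielded from epimerisation as hemiacetal 5), and NaBH4 then reduces the hemiacetal to the triol without touching the aryl ester; the minor syn isomer is removed by chromatography.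

**Step 3**
Reactants: 6 triol 4-[(1R,2R)-1,4-dihydroxy-2-(hydroxymethyl)butyl]-2-methoxyphenyl pivalate
Product: 8 hydroxy lactone 4-{(R)-hydroxy[(3R)-5-oxotetrahydrofuran-3-yl]methyl}-2-methoxyphenyl pivalate, via lactol 7 (not isolated)
Conditions: Cu(MeCN)4OTf (5 mol %), 2,2'-bipyridine (5 mol %), TEMPO (5 mol %), N-methylimidazole (10 mol %), air, MeCN, rt
Reagents that add atoms: none
Why: Cu/TEMPO aerobic alcohol oxidation run as a dehydrogenative lactonisation on the unprotected triol: the catalyst oxidises only the unhindered primary C9'–OH (the β-branched C9–OH and the secondary benzylic C7–OH are too hindered for this system), the aldehyde closes with O9 to the monosubstituted lactol 7 (closure with O7 would give a cis-4,5-disubstituted ring), and a second dehydrogenation gives the γ-lactone; C7 and C8 are not touched.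

**Step 4**
Reactants: 2 4-formyl-2-methoxyphenyl pivalate
Product: 9 4-(hydroxymethyl)-2-methoxyphenyl pivalate
Conditions: NaBH4, MeOH, 0 °C
Reagents that add atoms: none
Why: Chemoselective borohydride reduction of the aldehyde; the hindered aryl pivalate survives at 0 °C and no stereocentre is formed.

**Step 5**
Reactants: 9 4-(hydroxymethyl)-2-methoxyphenyl pivalate
Product: 10 4-(bromomethyl)-2-methoxyphenyl pivalate
Conditions: PBr3 (0.4 equiv), Et2O, 0 °C
Reagents that add atoms: phosphorus tribromide, BrP(Br)Br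
Why: Bromination of a primary benzylic alcohol through its phosphite ester with SN2 displacement by bromide; the acyloxy group keeps the benzyl bromide from ionising, and no stereocentre is involved.

**Step 6**
Reactants: 8 hydroxy lactone 4-{(R)-hydroxy[(3R)-5-oxotetrahydrofuran-3-yl]methyl}-2-methoxyphenyl pivalate; 10 4-(bromomethyl)-2-methoxyphenyl pivalate
Product: 11 4-{[(3R,4R)-4-{(R)-hydroxy[3-methoxy-4-(pivaloyloxy)phenyl]methyl}-2-oxotetrahydrofuran-3-yl]methyl}-2-methoxyphenyl pivalate
Conditions: LiN(SiMe3)2 (2.2 equiv), THF, −78 °C; DMPU, 10 (1.1 equiv), −78 → −40 °C; AcOH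
Reagents that add atoms: none
Why: Alkylation of a lactone enolate as its alkoxide–enolate dianion (Fráter–Seebach-type): the first equivalent of base makes the C7 alkoxide, the second the enolate, and the benzyl bromide enters the planar enolate anti to the bulky C4 substituent, setting C8' (R) as the 3,4-trans lactone; C7 and C8 are not enolisable and stay as set.

**Step 7**
Reactants: 11 4-{[(3R,4R)-4-{(R)-hydroxy[3-methoxy-4-(pivaloyloxy)phenyl]methyl}-2-oxotetrahydrofuran-3-yl]methyl}-2-methoxyphenyl pivalate
Product: 12 5-allohydroxymatairesinol (3R,4R)-4-[(R)-hydroxy(4-hydroxy-3-methoxyphenyl)methyl]-3-(4-hydroxy-3-methoxybenzyl)dihydrofuran-2(3H)-one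
Conditions: K2CO3 (0.2 equiv), MeOH, 0 °C → rt; then pH 5 phosphate buffer, EtOAc
Reagents that add atoms: none
Why: Base-catalysed transesterification (Zemplén-type methanolysis) of the two aryl esters, which have phenoxide leaving groups and cleave under conditions where the benzylic alcohol does not ionise; C8' already has the thermodynamic trans arrangement, so enolisation cannot scramble it, and any ring-opened methyl ester re-closes to the γ-lactone on mild acidification.

**Compound list**
1 | vanillin (4-hydroxy-3-methoxybenzaldehyde) | COc1cc(C=O)ccc1O | starting material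
2 | 4-formyl-2-methoxyphenyl pivalate | COc1cc(C=O)ccc1OC(=O)C(C)(C)C | intermediate
3 | 2,3-dihydrofuran | C1=COCC1 | starting material
4 | tetrahydrofuran-2-ol (racemic lactol of 4-hydroxybutanal; not isolated) | OC1CCCO1 | intermediate
5 | (2S,3R)-3-hydroxy-2-(2-hydroxyethyl)-3-[3-methoxy-4-(pivaloyloxy)phenyl]propanal, present as its cyclic hemiacetal (open form drawn; not isolated) | O=C[C@@H](CCO)[C@@H](O)c1ccc(OC(=O)C(C)(C)C)c(OC)c1 | intermediate
6 | 4-[(1R,2R)-1,4-dihydroxy-2-(hydroxymethyl)butyl]-2-methoxyphenyl pivalate | OC[C@@H](CCO)[C@@H](O)c1ccc(OC(=O)C(C)(C)C)c(OC)c1 | intermediate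
7 | 4-{(R)-hydroxy[(3R)-5-hydroxytetrahydrofuran-3-yl]methyl}-2-methoxyphenyl pivalate (anomer mixture; not isolated) | OC1C[C@H](CO1)[C@@H](O)c2ccc(OC(=O)C(C)(C)C)c(OC)c2 | intermediate
8 | 4-{(R)-hydroxy[(3R)-5-oxotetrahydrofuran-3-yl]methyl}-2-methoxyphenyl pivalate | O=C1C[C@H](CO1)[C@@H](O)c2ccc(OC(=O)C(C)(C)C)c(OC)c2 | intermediate
9 | 4-(hydroxymethyl)-2-methoxyphenyl pivalate | COc1cc(CO)ccc1OC(=O)C(C)(C)C | intermediate
10 | 4-(bromomethyl)-2-methoxyphenyl pivalate | COc1cc(CBr)ccc1OC(=O)C(C)(C)C | intermediate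
11 | 4-{[(3R,4R)-4-{(R)-hydroxy[3-methoxy-4-(pivaloyloxy)phenyl]methyl}-2-oxotetrahydrofuran-3-yl]methyl}-2-methoxyphenyl pivalate | COc1cc(C[C@H]2C(=O)OC[C@@H]2[C@@H](O)c2ccc(OC(=O)C(C)(C)C)c(OC)c2)ccc1OC(=O)C(C)(C)C | intermediate
12 | 5-allohydroxymatairesinol, (3R,4R)-4-[(R)-hydroxy(4-hydroxy-3-methoxyphenyl)methyl]-3-(4-hydroxy-3-methoxybenzyl)dihydrofuran-2(3H)-one | COc1cc(C[C@H]2C(=O)OC[C@@H]2[C@@H](O)c2ccc(O)c(OC)c2)ccc1O | target

**Total step count:** 7. **Longest linear sequence:** 5 (steps 1, 2, 3, 6, 7).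

**The three steps most likely to fail, with fallbacks**

The cross-aldol of step 2 is the weakest point. The donor is mostly tied up as lactol 4, the acceptor is only moderately electrophilic, and the anti:syn ratio of proline aldols with aromatic aldehydes is modest. If conversion or selectivity is poor, the C7–C8 bond is made by an auxiliary-controlled anti-aldol that sets out from 2 and returns at 6. (R)-4-Benzyl-2-oxazolidinone is N-acylated (n-BuLi, pent-4-enoyl chloride, THF, −78 °C) to (R)-4-benzyl-3-(pent-4-enoyl)oxazolidin-2-one F1. F1 and 2 react under MgCl2 (10 mol %), Et3N and Me3SiCl in EtOAc at rt. The chelated Z-enolate adds to the aldehyde anti to the benzyl group of the auxiliary and gives the anti-aldol silyl ether (4R)-4-benzyl-3-[(2S,3R)-3-[3-methoxy-4-(pivaloyloxy)phenyl]-2-(prop-2-en-1-yl)-3-(trimethylsilyloxy)propanoyl]oxazolidin-2-one F2. LiBH4/H2O in Et2O at 0 °C with citric acid work-up removes the auxiliary and the silyl group to give the diol 4-[(1R,2R)-1-hydroxy-2-(hydroxymethyl)pent-4-en-1-yl]-2-methoxyphenyl pivalate F3. Ozonolysis (O3, CH2Cl2/MeOH, −78 °C) with NaBH4 work-up turns the vinyl group into the CH2OH of C9' and gives triol 6.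

The oxidative lactonisation of step 3 relies on steric discrimination alone. Oxidation at C9–OH would give the regioisomeric lactone, closure through O7 the cis-fused isomer, and the lactol might stall before the second dehydrogenation. If that fails, C9' is brought in at the ester level so that no oxidation is needed; this sets out from 2 and returns at 8. L-Proline-catalysed cross-aldol of 2 with methyl 4-oxobutanoate (DMF, 4 °C) gives methyl (3S,4R)-3-formyl-4-hydroxy-4-[3-methoxy-4-(pivaloyloxy)phenyl]butanoate F4. NaBH4 (MeOH, 0 °C) reduces the aldehyde to methyl (3R,4R)-4-hydroxy-3-(hydroxymethyl)-4-[3-methoxy-4-(pivaloyloxy)phenyl]butanoate F5, which lactonises through the primary hydroxyl (PPTS cat., CH2Cl2, rt) to 8.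

The alkylation of step 6 runs on a dianion. The C7 alkoxide can shift the acyl group to give the isomeric lactone, can be O-benzylated, or can attack an aryl ester, and the trans:cis ratio may suffer. If so, the hydroxyl is masked first; this sets out from 8 and returns at 11. Et3SiCl and imidazole in DMF give the silyl ether 4-{(R)-[(3R)-5-oxotetrahydrofuran-3-yl](triethylsilyloxy)methyl}-2-methoxyphenyl pivalate F6. Alkylation of its mono-enolate (LiN(SiMe3)2 1.1 equiv, THF, −78 °C, then 10) gives the trans product 4-{[(3R,4R)-4-{(R)-[3-methoxy-4-(pivaloyloxy)phenyl](triethylsilyloxy)methyl}-2-oxotetrahydrofuran-3-yl]methyl}-2-methoxyphenyl pivalate F7, and HF·pyridine in THF at 0 °C removes the silyl group to give 11.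

**Further compounds**
F1 | step 2 | (R)-4-benzyl-3-(pent-4-enoyl)oxazolidin-2-one | C=CCCC(=O)N1[C@H](Cc2ccccc2)COC1=O
F2 | step 2 | (4R)-4-benzyl-3-[(2S,3R)-3-[3-methoxy-4-(pivaloyloxy)phenyl]-2-(prop-2-en-1-yl)-3-(trimethylsilyloxy)propanoyl]oxazolidin-2-one | O=C(N1[C@H](Cc2ccccc2)COC1=O)[C@@H](CC=C)[C@@H](O[Si](C)(C)C)c1ccc(OC(=O)C(C)(C)C)c(OC)c1
F3 | step 2 | 4-[(1R,2R)-1-hydroxy-2-(hydroxymethyl)pent-4-en-1-yl]-2-methoxyphenyl pivalate | OC[C@@H](CC=C)[C@@H](O)c1ccc(OC(=O)C(C)(C)C)c(OC)c1
F4 | step 3 | methyl (3S,4R)-3-formyl-4-hydroxy-4-[3-methoxy-4-(pivaloyloxy)phenyl]butanoate | O=C[C@@H](CC(=O)OC)[C@@H](O)c1ccc(OC(=O)C(C)(C)C)c(OC)c1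
F5 | step 3 | methyl (3R,4R)-4-hydroxy-3-(hydroxymethyl)-4-[3-methoxy-4-(pivaloyloxy)phenyl]butanoate | OC[C@@H](CC(=O)OC)[C@@H](O)c1ccc(OC(=O)C(C)(C)C)c(OC)c1
F6 | step 6 | 4-{(R)-[(3R)-5-oxotetrahydrofuran-3-yl](triethylsilyloxy)methyl}-2-methoxyphenyl pivalate | O=C1C[C@H](CO1)[C@@H](O[Si](CC)(CC)CC)c2ccc(OC(=O)C(C)(C)C)c(OC)c2
F7 | step 6 | 4-{[(3R,4R)-4-{(R)-[3-methoxy-4-(pivaloyloxy)phenyl](triethylsilyloxy)methyl}-2-oxotetrahydrofuran-3-yl]methyl}-2-methoxyphenyl pivalate | COc1cc(C[C@H]2C(=O)OC[C@@H]2[C@@H](O[Si](CC)(CC)CC)c2ccc(OC(=O)C(C)(C)C)c(OC)c2)ccc1OC(=O)C(C)(C)C
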